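**Retrosynthetic overview**

1. The last bond made is the exocyclic E‑olefin of ring A (the butyrolactone): Wittig reaction of an ester‑stabilized lactone ylide (C8, carries the S centre) with a C17 trienal that already holds ring B (the butenolide).
2. The ylide comes from the (S)‑γ‑lactone by α‑bromination and PPh3; ring A is closed by lactonization of a γ‑hydroxy ester whose stereocentre is set by ketoreductase reduction of an achiral γ‑keto ester (from 3‑methylbut‑2‑enoyl chloride and a zinc homoenolate).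
3. The trienal comes from Suzuki coupling of an (E,E)‑dienylboronate with 4‑bromofuran‑2(5H)‑one, followed by unmasking of a dimethyl acetal.
4. The dienylboronate comes from Takai–Utimoto boryl olefination of an E‑enal made from (2E,6E)‑farnesol; both trisubstituted E‑olefins are kept and the terminal isopropylidene is cut off (bromohydrin, epoxide, periodic acid).
5. Ring order: ring A is formed first (step 3); ring B is never formed but carried in ready‑made (step 14); no ring is made after that.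

Assumption: the (S)‑selective ketoreductase is picked from a commercial enzyme panel by a short screen on the keto ester of step 2; (2E,6E)‑farnesol, 4‑bromofuran‑2(5H)‑one and (3‑ethoxy‑3‑oxopropyl)zinc bromide (0.5 M in THF) are bought.

**Route**

Step 1
Reactants: 1 3‑methylbut‑2‑enoyl chloride; 2 (3‑ethoxy‑3‑oxopropyl)zinc bromide
Product: 3 ethyl 6‑methyl‑4‑oxohept‑5‑enoate
Conditions: Pd(PPh3)4 (3 mol %), THF, 0 °C → rt, 2 h
Reagents that add atoms: none
Why: Negishi‑type acylation, in which zerovalent palladium inserts into the C–Cl bond of the acid chloride, the ester‑chelated zinc homoenolate transmetalates without attacking its own ester, and reductive elimination gives the γ‑keto ester with the enone intact.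

Step 2
Reactants: 3 ethyl 6‑methyl‑4‑oxohept‑5‑enoate
Product: 4 ethyl (4S)‑4‑hydroxy‑6‑methylhept‑5‑enoate
Conditions: (S)‑selective ketoreductase (KRED, lyophilised), NADP+ (0.5 mol %), iPrOH (15 vol %), KH2PO4/K2HPO4 buffer (0.1 M, pH 7.0), MgSO4 (2 mM), 30 °C, 24 h
Reagents that add atoms: none
Why: Biocatalytic asymmetric carbonyl reduction, in which the ketoreductase (an NADPH‑dependent oxidoreductase of the alcohol dehydrogenase class, EC 1.1.1) delivers hydride from NADPH to the Re face of the ketone only, which sets the single stereocentre as S, leaves the conjugated C=C and the ester alone, and is driven by isopropanol‑coupled cofactor recycling.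

Step 3
Reactants: 4 ethyl (4S)‑4‑hydroxy‑6‑methylhept‑5‑enoate
Product: 5 (5S)‑5‑(2‑methylprop‑1‑en‑1‑yl)dihydrofuran‑2(3H)‑one
Conditions: PPTS (5 mol %), toluene, 40 °C, 3 h
Reagents that add atoms: none
Why: Acid‑catalysed lactonization (intramolecular transesterification) closes ring A without breaking the C–O bond at the stereocentre, and the weak acid does not ionize the allylic alcohol, so the S configuration is kept.

Step 4
Reactants: 5 (5S)‑5‑(2‑methylprop‑1‑en‑1‑yl)dihydrofuran‑2(3H)‑one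
Product: 8 (5S)‑3‑bromo‑5‑(2‑methylprop‑1‑en‑1‑yl)dihydrofuran‑2(3H)‑one (both C3 epimers), via lithium enolate 6 (not isolated), via silyl ketene acetal 7 (not isolated)
Conditions: LiN(iPr)2 (1.1 equiv), THF, −78 °C; Me3SiCl (1.2 equiv), −78 °C; NBS (1.05 equiv), THF, −78 → −30 °C
Reagents that add atoms: N‑bromosuccinimide, O=C1CCC(=O)N1Br (Br in 8); for 6 only lithium diisopropylamide, [Li+].CC(C)[N-]C(C)C; for 7 only chlorotrimethylsilane, C[Si](C)(C)Cl
Why: Kinetic enolization at C3, O‑silylation and electrophilic bromination of the silyl ketene acetal (far more nucleophilic than the trisubstituted olefin) give the α‑bromolactone, C5 is not involved, and the C3 configuration is irrelevant because C3 becomes sp2 later.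

Step 5
Reactants: 8 (5S)‑3‑bromo‑5‑(2‑methylprop‑1‑en‑1‑yl)dihydrofuran‑2(3H)‑one
Product: 9 triphenyl[(5S)‑5‑(2‑methylprop‑1‑en‑1‑yl)‑2‑oxooxolan‑3‑yl]phosphonium bromide
Conditions: PPh3 (1.2 equiv), THF, 65 °C, 36 h; salt precipitated with Et2O
Reagents that add atoms: triphenylphosphine, c1ccc(cc1)P(c1ccccc1)c1ccccc1
Why: SN2 quaternization of triphenylphosphine by the carbonyl‑activated secondary bromide gives the Wittig salt, as for the parent α‑bromobutyrolactone.

Step 6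
Reactants: 9 triphenyl[(5S)‑5‑(2‑methylprop‑1‑en‑1‑yl)‑2‑oxooxolan‑3‑yl]phosphonium bromide
Product: 10 (5S)‑5‑(2‑methylprop‑1‑en‑1‑yl)‑3‑(triphenyl‑λ5‑phosphanylidene)dihydrofuran‑2(3H)‑one
Conditions: aq. NaOH (1 M, 1.1 equiv), CH2Cl2, 0 °C, 10 min
Reagents that add atoms: none
Why: Deprotonation of the acidic α‑phosphonio lactone gives the isolable ester‑stabilized ylide, which passes into the organic phase before hydroxide can open the lactone.

Step 7
Reactants: 11 (2E,6E)‑farnesol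
Product: 12 (2E,6E)‑farnesyl acetate
Conditions: Ac2O (1.5 equiv), pyridine (2 equiv), DMAP (5 mol %), CH2Cl2, 0 °C → rt
Reagents that add atoms: acetic anhydride, CC(=O)OC(C)=O
Why: DMAP‑catalysed acylation protects the allylic alcohol and makes the 2,3‑olefin less electron‑rich for the next step.

Step 8
Reactants: 12 (2E,6E)‑farnesyl acetate
Product: 13 (2E,6E,10RS)‑10‑bromo‑11‑hydroxy‑3,7,11‑trimethyldodeca‑2,6‑dien‑1‑yl acetate
Conditions: NBS (1.1 equiv), THF/H2O (3:1), 0 °C, 1.5 h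
Reagents that add atoms: N‑bromosuccinimide, O=C1CCC(=O)N1Br; water, O
Why: van Tamelen terminal bromohydrin formation, in which the polyene coiled in aqueous THF exposes its terminal trisubstituted olefin to NBS and water opens the bromonium ion at the tertiary carbon (Markovnikov), giving a racemic C10 centre that is excised in step 10 and never reaches the target.

Step 9
Reactants: 13 (2E,6E,10RS)‑10‑bromo‑11‑hydroxy‑3,7,11‑trimethyldodeca‑2,6‑dien‑1‑yl acetate
Product: 15 (2E,6E)‑9‑[(2RS)‑3,3‑dimethyloxiran‑2‑yl]‑3,7‑dimethylnona‑2,6‑dien‑1‑ol (racemic 10,11‑epoxyfarnesol), via epoxy acetate 14 (not isolated)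
Conditions: K2CO3 (2.5 equiv), MeOH, rt, 3 h
Reagents that add atoms: none
Why: Intramolecular Williamson etherification of the bromohydrin closes the epoxide and the same K2CO3/MeOH transesterifies the acetate, which frees the allylic alcohol.

Step 10
Reactants: 15 (2E,6E)‑9‑[(2RS)‑3,3‑dimethyloxiran‑2‑yl]‑3,7‑dimethylnona‑2,6‑dien‑1‑ol
Product: 17 (4E,8E)‑10‑hydroxy‑4,8‑dimethyldeca‑4,8‑dienal, via triol 16 (not isolated)
Conditions: H5IO6 (1.2 equiv), THF/H2O (10:1), 0 °C, 45 min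
Reagents that add atoms: water, O (its oxygen enters 16 at C11 and leaves with acetone; the aldehyde oxygen of 17 is the former epoxide oxygen)
Why: Acid‑catalysed epoxide hydrolysis (water attacks the tertiary carbon) followed by Malaprade glycol cleavage removes the three terminal carbons as acetone and leaves the aldehyde, while the isolated olefins and the primary allylic alcohol are inert to periodate.

Step 11
Reactants: 17 (4E,8E)‑10‑hydroxy‑4,8‑dimethyldeca‑4,8‑dienal
Product: 18 (2E,6E)‑10,10‑dimethoxy‑3,7‑dimethyldeca‑2,6‑dien‑1‑ol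
Conditions: HC(OMe)3 (3 equiv), PPTS (5 mol %), MeOH, rt, 3 h; then NaHCO3
Reagents that add atoms: trimethyl orthoformate, COC(OC)OC
Why: Acid‑catalysed acetalization with the orthoformate as water scavenger masks the aldehyde as a dimethyl acetal that survives the oxidation, chromium and palladium steps, and PPTS in methanol does not touch the geraniol‑type allylic alcohol.

Step 12
Reactants: 18 (2E,6E)‑10,10‑dimethoxy‑3,7‑dimethyldeca‑2,6‑dien‑1‑ol
Product: 19 (2E,6E)‑10,10‑dimethoxy‑3,7‑dimethyldeca‑2,6‑dienal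
Conditions: activated MnO2 (15 equiv), CH2Cl2, rt, 4 h
Reagents that add atoms: none
Why: Chemoselective MnO2 oxidation of the allylic alcohol gives the E‑enal without isomerizing the trisubstituted olefin.

Step 13
Reactants: 19 (2E,6E)‑10,10‑dimethoxy‑3,7‑dimethyldeca‑2,6‑dienal
Product: 20 2‑[(1E,3E,7E)‑11,11‑dimethoxy‑4,8‑dimethylundeca‑1,3,7‑trien‑1‑yl]‑4,4,5,5‑tetramethyl‑1,3,2‑dioxaborolane
Conditions: Cl2CHB(pin) (2 equiv), CrCl2 (8 equiv), LiI (4 equiv, promoter), THF, rt, 12 h, dark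
Reagents that add atoms: 2‑(dichloromethyl)‑4,4,5,5‑tetramethyl‑1,3,2‑dioxaborolane, ClC(Cl)B1OC(C)(C)C(C)(C)O1
Why: Takai–Utimoto boryl olefination, in which the geminal dichromium reagent formed from the dichloromethylboronate adds 1,2 to the aldehyde and eliminates through the less crowded arrangement, so the new disubstituted olefin is E and the acetal is untouched.

Step 14
Reactants: 20 2‑[(1E,3E,7E)‑11,11‑dimethoxy‑4,8‑dimethylundeca‑1,3,7‑trien‑1‑yl]‑4,4,5,5‑tetramethyl‑1,3,2‑dioxaborolane; 21 4‑bromofuran‑2(5H)‑one (1.3 equiv)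
Product: 22 4‑[(1E,3E,7E)‑11,11‑dimethoxy‑4,8‑dimethylundeca‑1,3,7‑trien‑1‑yl]furan‑2(5H)‑one
Conditions: PdCl2(dppf) (5 mol %), K3PO4 (3 equiv), THF/H2O (9:1), 45 °C, 4 h, degassed, dark
Reagents that add atoms: none
Why: Suzuki–Miyaura coupling, in which zerovalent palladium inserts into the activated β‑bromo enoate C–Br bond, the dienylboronate transmetalates and reductive elimination joins the two sp2 carbons with retention of the E,E‑diene geometry, bringing in ring B ready‑made.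

Step 15
Reactants: 22 4‑[(1E,3E,7E)‑11,11‑dimethoxy‑4,8‑dimethylundeca‑1,3,7‑trien‑1‑yl]furan‑2(5H)‑one
Product: 23 (4E,8E,10E)‑4,8‑dimethyl‑11‑(5‑oxo‑2,5‑dihydrofuran‑3‑yl)undeca‑4,8,10‑trienal
Conditions: aq. HCl (1 M)/THF (1:5), 0 °C → rt, 1 h
Reagents that add atoms: water, O
Why: Mild aqueous acid hydrolyses the dimethyl acetal through its oxocarbenium ion to the aldehyde, and the butenolide and the conjugated triene are stable to dilute acid at room temperature.

Step 16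
Reactants: 23 (4E,8E,10E)‑4,8‑dimethyl‑11‑(5‑oxo‑2,5‑dihydrofuran‑3‑yl)undeca‑4,8,10‑trienal; 10 (5S)‑5‑(2‑methylprop‑1‑en‑1‑yl)‑3‑(triphenyl‑λ5‑phosphanylidene)dihydrofuran‑2(3H)‑one (1.3 equiv)
Product: 24 (3E,5S)‑3‑[(4E,8E,10E)‑4,8‑dimethyl‑11‑(5‑oxo‑2,5‑dihydrofuran‑3‑yl)undeca‑4,8,10‑trien‑1‑ylidene]‑5‑(2‑methylprop‑1‑en‑1‑yl)dihydrofuran‑2(3H)‑one
Conditions: toluene, 70 °C, 14 h, dark, BHT (trace); minor Z isomer removed by chromatography
Reagents that add atoms: none
Why: Wittig olefination with an ester‑stabilized ylide under neutral conditions goes through the lower‑energy trans‑oxaphosphetane and gives the E‑alkylidene lactone (chain trans to the lactone carbonyl), while the butenolide, the triene and the S centre at C5 are not touched.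

**Compound list**

1 | 3‑methylbut‑2‑enoyl chloride | CC(C)=CC(=O)Cl | starting material
2 | (3‑ethoxy‑3‑oxopropyl)zinc bromide | CCOC(=O)CC[Zn]Br | starting material
3 | ethyl 6‑methyl‑4‑oxohept‑5‑enoate | CCOC(=O)CCC(=O)C=C(C)C | intermediate
4 | ethyl (4S)‑4‑hydroxy‑6‑methylhept‑5‑enoate | CC(C)=C[C@@H](O)CCC(=O)OCC | intermediate
5 | (5S)‑5‑(2‑methylprop‑1‑en‑1‑yl)dihydrofuran‑2(3H)‑one | CC(C)=C[C@@H]1CCC(=O)O1 | intermediate
6 | lithium (5S)‑5‑(2‑methylprop‑1‑en‑1‑yl)‑4,5‑dihydrofuran‑2‑olate (lithium enolate, formed in the flask) | CC(C)=C[C@@H]1CC=C([O-])O1.[Li+] | intermediate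
7 | trimethyl{[(5S)‑5‑(2‑methylprop‑1‑en‑1‑yl)‑4,5‑dihydrofuran‑2‑yl]oxy}silane (silyl ketene acetal, formed in the flask) | CC(C)=C[C@@H]1CC=C(O[Si](C)(C)C)O1 | intermediate
8 | (5S)‑3‑bromo‑5‑(2‑methylprop‑1‑en‑1‑yl)dihydrofuran‑2(3H)‑one (both C3 epimers) | CC(C)=C[C@@H]1CC(Br)C(=O)O1 | intermediate
9 | triphenyl[(5S)‑5‑(2‑methylprop‑1‑en‑1‑yl)‑2‑oxooxolan‑3‑yl]phosphonium bromide | CC(C)=C[C@@H]1CC([P+](c2ccccc2)(c2ccccc2)c2ccccc2)C(=O)O1.[Br-] | intermediate
10 | (5S)‑5‑(2‑methylprop‑1‑en‑1‑yl)‑3‑(triphenyl‑λ5‑phosphanylidene)dihydrofuran‑2(3H)‑one | CC(C)=C[C@@H]1CC(=P(c2ccccc2)(c2ccccc2)c2ccccc2)C(=O)O1 | intermediate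
11 | (2E,6E)‑farnesol | CC(C)=CCC/C(C)=C/CC/C(C)=C/CO | starting material
12 | (2E,6E)‑farnesyl acetate | CC(C)=CCC/C(C)=C/CC/C(C)=C/COC(C)=O | intermediate
13 | (2E,6E,10RS)‑10‑bromo‑11‑hydroxy‑3,7,11‑trimethyldodeca‑2,6‑dien‑1‑yl acetate (racemic) | CC(C)(O)C(Br)CC/C(C)=C/CC/C(C)=C/COC(C)=O | intermediate
14 | (2E,6E)‑9‑[(2RS)‑3,3‑dimethyloxiran‑2‑yl]‑3,7‑dimethylnona‑2,6‑dien‑1‑yl acetate (racemic, formed in the flask) | CC1(C)OC1CC/C(C)=C/CC/C(C)=C/COC(C)=O | intermediate
15 | (2E,6E)‑9‑[(2RS)‑3,3‑dimethyloxiran‑2‑yl]‑3,7‑dimethylnona‑2,6‑dien‑1‑ol (racemic) | CC1(C)OC1CC/C(C)=C/CC/C(C)=C/CO | intermediate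
16 | (2E,6E,10RS)‑3,7,11‑trimethyldodeca‑2,6‑diene‑1,10,11‑triol (racemic, formed in the flask) | CC(C)(O)C(O)CC/C(C)=C/CC/C(C)=C/CO | intermediate
17 | (4E,8E)‑10‑hydroxy‑4,8‑dimethyldeca‑4,8‑dienal | O=CCC/C(C)=C/CC/C(C)=C/CO | intermediate
18 | (2E,6E)‑10,10‑dimethoxy‑3,7‑dimethyldeca‑2,6‑dien‑1‑ol | COC(OC)CC/C(C)=C/CC/C(C)=C/CO | intermediate
19 | (2E,6E)‑10,10‑dimethoxy‑3,7‑dimethyldeca‑2,6‑dienal | COC(OC)CC/C(C)=C/CC/C(C)=C/C=O | intermediate
20 | 2‑[(1E,3E,7E)‑11,11‑dimethoxy‑4,8‑dimethylundeca‑1,3,7‑trien‑1‑yl]‑4,4,5,5‑tetramethyl‑1,3,2‑dioxaborolane | COC(OC)CC/C(C)=C/CC/C(C)=C/C=C/B1OC(C)(C)C(C)(C)O1 | intermediate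
21 | 4‑bromofuran‑2(5H)‑one | BrC1=CC(=O)OC1 | starting material
22 | 4‑[(1E,3E,7E)‑11,11‑dimethoxy‑4,8‑dimethylundeca‑1,3,7‑trien‑1‑yl]furan‑2(5H)‑one | COC(OC)CC/C(C)=C/CC/C(C)=C/C=C/C1=CC(=O)OC1 | intermediate
23 | (4E,8E,10E)‑4,8‑dimethyl‑11‑(5‑oxo‑2,5‑dihydrofuran‑3‑yl)undeca‑4,8,10‑trienal | O=CCC/C(C)=C/CC/C(C)=C/C=C/C1=CC(=O)OC1 | intermediate
24 | (3E,5S)‑3‑[(4E,8E,10E)‑4,8‑dimethyl‑11‑(5‑oxo‑2,5‑dihydrofuran‑3‑yl)undeca‑4,8,10‑trien‑1‑ylidene]‑5‑(2‑methylprop‑1‑en‑1‑yl)dihydrofuran‑2(3H)‑one | CC(C)=C[C@@H]1C/C(=C\CC/C(C)=C/CC/C(C)=C/C=C/C2=CC(=O)OC2)C(=O)O1 | target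

**Step count and risks**

Total step count: 16. Longest linear sequence: 10 steps (11 → 24, steps 7–16); the lactone branch is 6 steps (1 → 10) and joins in step 16.

Steps most likely to fail:

Step 4 (α‑bromination of the allylic lactone; over‑bromination or attack of NBS on the olefin, followed by a slow SN2 on a secondary bromide). The fallback gives up the phosphorus ylide and makes the exocyclic olefin by aldol addition and elimination. It sets out from lactone 5, whose lithium enolate 6 (LiN(iPr)2, THF, −78 °C) is added to aldehyde 23 at −78 °C with a short contact time and an NH4Cl quench. This gives the aldol adduct (5S)‑3‑[(4E,8E,10E)‑1‑hydroxy‑4,8‑dimethyl‑11‑(5‑oxo‑2,5‑dihydrofuran‑3‑yl)undeca‑4,8,10‑trien‑1‑yl]‑5‑(2‑methylprop‑1‑en‑1‑yl)dihydrofuran‑2(3H)‑one F1 as a diastereomer mixture. MsCl/Et3N (CH2Cl2, 0 °C) converts it into (4E,8E,10E)‑4,8‑dimethyl‑1‑[(5S)‑5‑(2‑methylprop‑1‑en‑1‑yl)‑2‑oxooxolan‑3‑yl]‑11‑(5‑oxo‑2,5‑dihydrofuran‑3‑yl)undeca‑4,8,10‑trien‑1‑yl methanesulfonate F2. DBU (CH2Cl2, 0 °C → rt) then eliminates by an E1cB pathway to the more stable E‑alkylidene lactone, so the fallback comes back to the route at target 24 and replaces steps 4–6 and 16.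

Step 13 (chromium boryl olefination of a β,β‑disubstituted enal; conversion and E/Z ratio uncertain). The fallback builds the dienylboronate through an alkyne instead of a carbonyl olefination. It sets out from enal 19: Corey–Fuchs dibromo‑olefination (CBr4, PPh3, Et3N, CH2Cl2, 0 °C) gives (3E,7E)‑1,1‑dibromo‑11,11‑dimethoxy‑4,8‑dimethylundeca‑1,3,7‑triene F3. n‑BuLi (2.2 equiv, THF, −78 °C, then water) converts it into (3E,7E)‑11,11‑dimethoxy‑4,8‑dimethylundeca‑3,7‑dien‑1‑yne F4. Zirconium‑catalysed syn‑hydroboration with pinacolborane (Cp2ZrHCl 10 mol %, Et3N, 50 °C) places boron on the terminal carbon with E geometry, so the fallback comes back to the route at boronate 20.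

Step 14 (Suzuki coupling; the bromobutenolide is sensitive to aqueous base and the dienylboronate may protodeboronate). The fallback reverses the polarity of the coupling and runs it base‑free as a Stille reaction. It sets out from enal 19 and bromide 21. Takai iodo‑olefination of 19 (CHI3, CrCl2, THF/1,4‑dioxane, 0 °C, dark) gives (1E,3E,7E)‑1‑iodo‑11,11‑dimethoxy‑4,8‑dimethylundeca‑1,3,7‑triene F5. Bromide 21 is stannylated ((Bu3Sn)2, Pd(PPh3)4, THF, 65 °C) to 4‑(tributylstannyl)furan‑2(5H)‑one F6. Stille coupling of F5 with F6 (Pd2(dba)3, AsPh3, CuI, DMF, rt, dark) under neutral conditions gives the triene butenolide, so the fallback comes back to the route at 22 and replaces steps 13 and 14.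

**Further compounds**

F1 | step 4 | (5S)‑3‑[(4E,8E,10E)‑1‑hydroxy‑4,8‑dimethyl‑11‑(5‑oxo‑2,5‑dihydrofuran‑3‑yl)undeca‑4,8,10‑trien‑1‑yl]‑5‑(2‑methylprop‑1‑en‑1‑yl)dihydrofuran‑2(3H)‑one (diastereomer mixture) | CC(C)=C[C@@H]1CC(C(O)CC/C(C)=C/CC/C(C)=C/C=C/C2=CC(=O)OC2)C(=O)O1
F2 | step 4 | (4E,8E,10E)‑4,8‑dimethyl‑1‑[(5S)‑5‑(2‑methylprop‑1‑en‑1‑yl)‑2‑oxooxolan‑3‑yl]‑11‑(5‑oxo‑2,5‑dihydrofuran‑3‑yl)undeca‑4,8,10‑trien‑1‑yl methanesulfonate (diastereomer mixture) | CC(C)=C[C@@H]1CC(C(OS(C)(=O)=O)CC/C(C)=C/CC/C(C)=C/C=C/C2=CC(=O)OC2)C(=O)O1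
F3 | step 13 | (3E,7E)‑1,1‑dibromo‑11,11‑dimethoxy‑4,8‑dimethylundeca‑1,3,7‑triene | COC(OC)CC/C(C)=C/CC/C(C)=C/C=C(Br)Br
F4 | step 13 | (3E,7E)‑11,11‑dimethoxy‑4,8‑dimethylundeca‑3,7‑dien‑1‑yne | COC(OC)CC/C(C)=C/CC/C(C)=C/C#C
F5 | step 14 | (1E,3E,7E)‑1‑iodo‑11,11‑dimethoxy‑4,8‑dimethylundeca‑1,3,7‑triene | COC(OC)CC/C(C)=C/CC/C(C)=C/C=C/I
F6 | step 14 | 4‑(tributylstannyl)furan‑2(5H)‑one | CCCC[Sn](CCCC)(CCCC)C1=CC(=O)OC1
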